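**Plan**

1. Cuts: the three allyl esters (last step), the ester between the central isocitrate carboxyl and the 4α-CH2OH of the second drimane, both C-11–O ether bonds (aldehyde + isocitrate alcohol), and the isocitrate C-3–C-4 bonds back to (R)-malic acid.
2. Second drimane: cut C-4–C-5 and C-9–C-10 to an epoxy-farnesyl acetate (Sharpless epoxide, Ti(III) radical bicyclisation, ring A then ring B).
3. Albicanyl unit: cut C-1–C-10 and C-3–C-4, which removes C-1 to C-3 as a propene 1,3-dianion equivalent and leaves ring B.
4. Enabling feature: ring B with C-5, the C-4 CMe2 carbon, the C-10 methyl, the C-8 carbonyl and a C-9=C-10 enone is (+)-verbenone; its cyclobutane bond C-4–C-7 lies α to C-8 and is a masked C-4 cation, and the enone (with a C-9 ester as future C-11) is the C-10 acceptor.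
5. Forward: verbenone → C-9 ester → one-flask (3+3) annulation of ring A onto ring B (trans-decalin β-keto ester) → albicanal; farnesyl acetate → 4α-oxygenated albicanal; two reductive etherifications with malate-derived isocitrates, one esterification, deallylation.
6. Stereochemistry: C-5 of verbenone sets C-10 (attack anti to the CMe2 bridge) and C-9 equilibrates equatorial; (R)-malic acid gives isocitrate C-2 and directs C-3 (Fráter–Seebach); the Sharpless epoxide carbon sets C-5, C-9, C-10 and C-4 of the second drimane.

Key step: step 4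

Remark 1: drimane locants are used (C-11 on C-9, C-12 the exocyclic methylene carbon on C-8); the oxygenated equatorial (4α) carbon on C-4 of the second drimane is called C-13 here; "albican-11-yl" is (5S,9S,10S)-drim-8(12)-en-11-yl; isocitrate carbons are C-1 (methyl ester), C-2 (O-bearing), C-3, C-4 (CH2), C-5, and C-6 for the central carboxyl.

Remark 2: enantiopure (1R,5R)-(+)-verbenone is assumed (accessible from (+)-α-pinene if commercial material needs upgrading); C-9 of β-keto esters 7 and 8 is assumed to settle as the equatorial ester through the enol, so only that epimer is drawn; 6 is drawn without configuration at its two transient centres.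

**Route**

Step 1
Reactants: 1 (1R,5R)-(+)-verbenone
Product: 2 3-iodoverbenone (bridgehead configuration of 1)
Conditions: I2, pyridine, DMAP (cat.), CH2Cl2, rt
Reagents that add atoms: iodine (II)
Why: Johnson-type α-iodination of a cyclic enone (conjugate addition of pyridine, iodination, elimination) should place iodine on the vinylic C-3 without touching the bridgehead stereocentres.

Step 2
Reactants: 2 3-iodoverbenone
Product: 3 methyl 4,6,6-trimethyl-2-oxobicyclo[3.1.1]hept-3-ene-3-carboxylate (bridgehead configuration of 1)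
Conditions: Pd(OAc)2 (5 mol%), dppf, CO (1 atm), MeOH, Et3N, DMF, 60 °C
Reagents that add atoms: carbon monoxide ([C-]#[O+]); methanol (CO)
Why: Palladium-catalysed alkoxycarbonylation of the α-iodoenone (oxidative addition, CO insertion, methanolysis) should give the alkylidene β-keto ester that carries the future C-11 and doubly activates the β-carbon (drimane C-10).

Step 3
Reactants: 4 allyltrimethylsilane
Product: 5 (E)-1,3-bis(trimethylsilyl)propene
Conditions: s-BuLi, TMEDA, THF, −78 °C; then TMSCl
Reagents that add atoms: chlorotrimethylsilane (C[Si](C)(C)Cl)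
Why: Deprotonation of the allylsilane and γ-silylation of the (trimethylsilyl)allyl anion is a known route to the (E)-1,3-bis(silyl)propene, a propene 1,3-dianion equivalent.

Step 4
Reactants: 3 methyl 4,6,6-trimethyl-2-oxobicyclo[3.1.1]hept-3-ene-3-carboxylate; 5 (E)-1,3-bis(trimethylsilyl)propene
Product: 7 methyl (1R,4aS,8aS)-5,5,8a-trimethyl-2-oxo-1,2,3,4,4a,5,6,8a-octahydronaphthalene-1-carboxylate, via conjugate adduct 6 (not isolated)
Conditions: TiCl4 (2.2 equiv), CH2Cl2, −78 °C; then i-PrOH (1.0 equiv), −78 → 0 °C
Reagents that add atoms: none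
Why: Proposed new method: TiCl4 chelates the alkylidene β-keto ester of 3 and the allylsilane 5 adds through its silyl-bearing vinylic carbon to the β-carbon (drimane C-10) in a Hosomi–Sakurai conjugate SE2′ step, after which one equivalent of 2-propanol protonates the titanium enolate to the keto ester 6. The Lewis-acid-bound C-8 carbonyl then accepts the electrons of the strained cyclobutane bond between its α-carbon (C-7) and the CMe2 carbon (C-4), and the tertiary C-4 cation is captured by the terminal carbon of the α-silyl allyl group with loss of the second silyl group, which leaves the C-1=C-2 alkene. The closest known reaction types are the Sakurai conjugate allylation of alkylidene β-keto esters, the Lewis acid opening of pinane cyclobutyl ketones such as nopinone, the allylsilane-terminated cation–olefin cyclisation and the use of 1,3-bis(silyl)propenes as propene 1,3-dianion equivalents; their union in one flask as a (3+3) annulation has not been shown. Ring A closes in a 6-endo-trig cation–olefin mode on the allylsilane π bond. The new quaternary C-10 is controlled by the bicyclo[3.1.1] skeleton, because the nucleophile must enter anti to the CMe2 bridge that is bonded to the resident stereocentre C-5, so that the C-10 chain and C-4 are trans on ring B and the decalin is trans-fused, while C-9 settles as the equatorial ester by enolisation. The step needs conjugate addition to outrun ionisation of the cyclobutane, which the doubly activated acceptor at −78 °C should secure, and it needs γ-attack in both silyl transfers, which the β-silicon effect dictates.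

Step 5
Reactants: 7 Δ1 keto ester
Product: 8 methyl (1R,4aS,8aS)-5,5,8a-trimethyl-2-oxodecahydronaphthalene-1-carboxylate
Conditions: H2 (1 atm), Pd/C, EtOAc, rt
Reagents that add atoms: none
Why: Heterogeneous hydrogenation should saturate the cis-disubstituted C-1=C-2 alkene, the helper left by the silyl termination, and creates no stereocentre.

Step 6
Reactants: 8 keto ester
Product: 9 methyl albicanate [methyl (1S,4aS,8aS)-5,5,8a-trimethyl-2-methylidenedecahydronaphthalene-1-carboxylate]
Conditions: Zn, CH2Br2, TiCl4, THF/CH2Cl2, 0 °C → rt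
Reagents that add atoms: dibromomethane (BrCBr)
Why: Takai–Lombardo methylenation is non-basic, so the acidic, epimerisable C-9–H and the ester should survive while the C-8 ketone becomes the exocyclic methylene.

Step 7
Reactants: 9 methyl albicanate
Product: 10 (+)-albicanol [(5S,9S,10S)-drim-8(12)-en-11-ol]
Conditions: LiAlH4, Et2O, 0 °C
Reagents that add atoms: none
Why: Hydride reduction of the ester to the primary alcohol changes no stereocentre.

Step 8
Reactants: 10 (+)-albicanol
Product: 11 albicanal [(5S,9S,10S)-drim-8(12)-en-11-al]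
Conditions: Dess–Martin periodinane, NaHCO3, CH2Cl2, 0 °C
Reagents that add atoms: none
Why: Buffered Dess–Martin oxidation gives the β,γ-unsaturated aldehyde without base, so C-9 should not epimerise and the alkene should not move into conjugation.

Step 9
Reactants: 12 (R)-malic acid
Product: 14 (R)-malic acid 1-methyl ester [(3R)-3-hydroxy-4-methoxy-4-oxobutanoic acid], via O-trifluoroacetylmalic anhydride 13 (not isolated)
Conditions: (CF3CO)2O, 0 °C → rt; then MeOH, rt
Reagents that add atoms: methanol (CO)
Why: The O-trifluoroacetyl cyclic anhydride is opened by methanol regioselectively at the carbonyl next to the acyloxy carbon (known for malic acid) and then deacylated, so C-2 keeps its configuration.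

Step 10
Reactants: 14 (R)-malic acid 1-methyl ester
Product: 15 4-tert-butyl 1-methyl (R)-malate
Conditions: Me2NCH(OtBu)2, toluene, 80 °C
Reagents that add atoms: N,N-dimethylformamide di-tert-butyl acetal (CN(C)C(OC(C)(C)C)OC(C)(C)C)
Why: Esterification with the DMF acetal tert-butylates only the carboxylic acid and leaves the secondary alcohol free.

Step 11
Reactants: 15 4-tert-butyl 1-methyl (R)-malate
Product: 16 3-allyl 2-tert-butyl 1-methyl (1R,2S)-1-hydroxypropane-1,2,3-tricarboxylate [protected (2R,3S)-isocitrate]
Conditions: LDA (2.2 equiv), THF, −78 → −20 °C; allyl bromoacetate, −78 → −50 °C; AcOH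
Reagents that add atoms: allyl bromoacetate (C=CCOC(=O)CBr)
Why: Fráter–Seebach alkylation, in which the chelated alkoxide–enolate dianion is attacked anti to the C-1 ester, should set C-3 as S and so give the (2R,3S)-isocitrate skeleton.

Step 12
Reactants: 16 hydroxy triester
Product: 17 O-trimethylsilyl ether of 16
Conditions: TMSCl, imidazole, CH2Cl2, 0 °C
Reagents that add atoms: chlorotrimethylsilane (C[Si](C)(C)Cl)
Why: Standard silylation of the secondary alcohol gives the silyl ether needed as oxygen nucleophile, used without chromatography.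

Step 13
Reactants: 11 albicanal; 17 O-trimethylsilyl ether
Product: 18 3-allyl 2-tert-butyl 1-methyl (1R,2S)-1-(albican-11-yloxy)propane-1,2,3-tricarboxylate
Conditions: Et3SiH, TMSOTf (0.2 equiv), CH2Cl2, −78 °C
Reagents that add atoms: none
Why: Reductive etherification (Noyori-type mixed acetal formation, ionisation to the oxocarbenium ion, hydride transfer from Et3SiH) makes the hindered C-11–O bond without base, and no bond to C-9 or to isocitrate C-2 is broken, so both should be kept.

Step 14
Reactants: 18 ether triester
Product: 20 (1R,2S)-1-(albican-11-yloxy)propane-1,2,3-tricarboxylic acid 3-allyl 1-methyl diester (free central acid), via trimethylsilyl ester 19 (not isolated)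
Conditions: TMSOTf, 2,6-lutidine, CH2Cl2, 0 °C → rt; then pH 4 buffer
Reagents that add atoms: none
Why: Silyl triflate cleavage of the tert-butyl ester (O-silylation, loss of isobutene) under lutidine buffering spares the allyl and methyl esters and the acid-sensitive exocyclic alkene.

Step 15
Reactants: 14 (R)-malic acid 1-methyl ester
Product: 21 4-allyl 1-methyl (R)-malate
Conditions: allyl bromide, KHCO3, DMF, rt
Reagents that add atoms: allyl bromide (C=CCBr)
Why: SN2 alkylation of the carboxylate esterifies the acid selectively, because hydrogencarbonate does not deprotonate the alcohol.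

Step 16
Reactants: 21 4-allyl 1-methyl (R)-malate
Product: 22 2,3-diallyl 1-methyl (1R,2S)-1-hydroxypropane-1,2,3-tricarboxylate
Conditions: LDA (2.2 equiv), THF, −78 → −20 °C; allyl bromoacetate, −78 → −50 °C; AcOH
Reagents that add atoms: allyl bromoacetate (C=CCOC(=O)CBr)
Why: Fráter–Seebach alkylation as in step 11 should set C-3 as S by attack anti to the C-1 ester of the chelated dianion.

Step 17
Reactants: 22 hydroxy triester
Product: 23 O-trimethylsilyl ether of 22
Conditions: TMSCl, imidazole, CH2Cl2, 0 °C
Reagents that add atoms: chlorotrimethylsilane (C[Si](C)(C)Cl)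
Why: Standard silylation of the secondary alcohol, as in step 12.

Step 18
Reactants: 24 (2E,6E)-farnesyl acetate
Product: 25 (2E,6E,10E)-12-hydroxyfarnesyl acetate
Conditions: SeO2 (cat.), t-BuOOH, salicylic acid (cat.), CH2Cl2, rt
Reagents that add atoms: tert-butyl hydroperoxide (CC(C)(C)OO)
Why: Sharpless–Umbreit allylic oxidation (ene reaction, [2,3]-shift) is selective for the (E)-methyl group of the terminal trisubstituted alkene of farnesyl derivatives.

Step 19
Reactants: 25 12-hydroxyfarnesyl acetate
Product: 26 (2E,6E,10S,11S)-10,11-epoxy-12-hydroxyfarnesyl acetate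
Conditions: Ti(OiPr)4, L-(+)-DET, t-BuOOH, 4 Å MS, CH2Cl2, −20 °C
Reagents that add atoms: tert-butyl hydroperoxide (CC(C)(C)OO)
Why: Katsuki–Sharpless epoxidation of the (E)-2-methyl allylic alcohol with L-(+)-tartrate should give the (10S,11S)-epoxide (same facial sense as (2S,3S)-epoxygeraniol) and leaves the two remote alkenes untouched.

Step 20
Reactants: 26 epoxy alcohol
Product: 27 12-O-tert-butyldimethylsilyl ether of 26
Conditions: TBSCl, imidazole, DMF, rt
Reagents that add atoms: tert-butyldimethylsilyl chloride (CC(C)(C)[Si](C)(C)Cl)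
Why: Standard silylation of the primary alcohol.

Step 21
Reactants: 27 silyl-protected epoxy-polyene
Product: 29 3β-hydroxy-13-(tert-butyldimethylsilyloxy)albicanyl acetate, via 3-O-trimethylsilyl ether 28 (not isolated)
Conditions: Cp2TiCl2 (0.2 equiv), Mn, TMSCl, 2,4,6-collidine, THF, rt; then 1 M HCl/THF (brief)
Reagents that add atoms: none
Why: Ti(III)-mediated radical opening of the epoxide (Nugent–RajanBabu type, catalytic Cuerva–Oltra variant) gives the tertiary C-4 radical, which closes rings A and B by two 6-endo-trig cyclisations through a chair–chair transition state with the C-3 O–Ti bond equatorial, so that the epoxide carbon sets C-5, C-10 and C-9, the larger CH2OTBS group should go equatorial at C-4, and the last radical ends as the exocyclic alkene.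

Step 22
Reactants: 29 3β-alcohol
Product: 30 3-O-(imidazol-1-ylthiocarbonyl) derivative of 29
Conditions: 1,1′-thiocarbonyldiimidazole, DMAP, ClCH2CH2Cl, reflux
Reagents that add atoms: 1,1′-thiocarbonyldiimidazole (S=C(n1ccnc1)n1ccnc1)
Why: Thioacylation of the hindered equatorial alcohol prepares the Barton–McCombie substrate.

Step 23
Reactants: 30 thiocarbonylimidazolide
Product: 31 13-(tert-butyldimethylsilyloxy)albicanyl acetate
Conditions: Bu3SnH, AIBN, toluene, 110 °C
Reagents that add atoms: none
Why: Barton–McCombie radical deoxygenation removes the helper C-3 oxygen, and the secondary C-3 radical has no alkene within reach before it is reduced.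

Step 24
Reactants: 31 acetate
Product: 32 13-(tert-butyldimethylsilyloxy)albicanol
Conditions: K2CO3, MeOH, rt
Reagents that add atoms: none
Why: Methanolysis frees the C-11 alcohol while the silyl ether stays.

Step 25
Reactants: 32 alcohol
Product: 33 13-(tert-butyldimethylsilyloxy)albicanal
Conditions: Dess–Martin periodinane, NaHCO3, CH2Cl2, 0 °C
Reagents that add atoms: none
Why: Buffered Dess–Martin oxidation as in step 8 should give the aldehyde without epimerisation at C-9.

Step 26
Reactants: 33 aldehyde; 23 O-trimethylsilyl ether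
Product: 34 2,3-diallyl 1-methyl (1R,2S)-1-{[13-(tert-butyldimethylsilyloxy)albican-11-yl]oxy}propane-1,2,3-tricarboxylate
Conditions: Et3SiH, TMSOTf (0.2 equiv), CH2Cl2, −78 °C
Reagents that add atoms: none
Why: Reductive etherification as in step 13 forms the second C-11–O bond with C-9 and isocitrate C-2 untouched, and the primary TBS ether should survive the catalytic silyl triflate at low temperature.

Step 27
Reactants: 34 silyl ether
Product: 35 2,3-diallyl 1-methyl (1R,2S)-1-[(13-hydroxyalbican-11-yl)oxy]propane-1,2,3-tricarboxylate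
Conditions: HF·pyridine, pyridine, THF, 0 °C → rt
Reagents that add atoms: none
Why: Fluoride desilylation buffered with pyridine frees the 4α-hydroxymethyl group without touching the esters or the exocyclic alkene.

Step 28
Reactants: 20 acid; 35 alcohol
Product: 36 tris-allyl ester of the target (ester link between the central carboxyl of 20 and C-13–OH of 35)
Conditions: 2,4,6-trichlorobenzoyl chloride, Et3N, THF, rt; then 35, DMAP, toluene, rt
Reagents that add atoms: none
Why: Yamaguchi esterification (mixed anhydride, DMAP acyl transfer) joins the α-branched acid to the neopentyl-type primary alcohol at room temperature, which should keep the C-3 stereocentre of the acid.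

Step 29
Reactants: 36 tris-allyl ester
Product: 37 CNP0420141.2 (target)
Conditions: Pd(PPh3)4 (10 mol%), morpholine, THF, rt; then dilute acid work-up
Reagents that add atoms: none
Why: Pd(0)-catalysed deallylation (π-allyl formation, capture by morpholine) frees the three acids under neutral conditions that spare the methyl esters, the hindered ester link and both exocyclic alkenes.

**Compound list**

1 | (1R,5R)-(+)-verbenone | C1[C@@H]2C(C)=CC(=O)[C@H]1C2(C)C | starting material
2 | 3-iodoverbenone | C1[C@@H]2C(C)=C(I)C(=O)[C@H]1C2(C)C | intermediate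
3 | methyl 4,6,6-trimethyl-2-oxobicyclo[3.1.1]hept-3-ene-3-carboxylate | C1[C@@H]2C(C)=C(C(=O)OC)C(=O)[C@H]1C2(C)C | intermediate
4 | allyltrimethylsilane | C=CC[Si](C)(C)C | starting material
5 | (E)-1,3-bis(trimethylsilyl)propene | C[Si](C)(C)C/C=C/[Si](C)(C)C | intermediate
6 | methyl 4,6,6-trimethyl-2-oxo-4-[1-(trimethylsilyl)prop-2-enyl]bicyclo[3.1.1]heptane-3-carboxylate (new group anti to the CMe2 bridge) | C1[C@@H]2[C@](C)(C(C=C)[Si](C)(C)C)C(C(=O)OC)C(=O)[C@H]1C2(C)C | intermediate
7 | methyl (1R,4aS,8aS)-5,5,8a-trimethyl-2-oxo-1,2,3,4,4a,5,6,8a-octahydronaphthalene-1-carboxylate | O=C1CC[C@H]2C(C)(C)CC=C[C@]2(C)[C@H]1C(=O)OC | intermediate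
8 | methyl (1R,4aS,8aS)-5,5,8a-trimethyl-2-oxodecahydronaphthalene-1-carboxylate | O=C1CC[C@H]2C(C)(C)CCC[C@]2(C)[C@H]1C(=O)OC | intermediate
9 | methyl albicanate | C=C1CC[C@H]2C(C)(C)CCC[C@]2(C)[C@H]1C(=O)OC | intermediate
10 | (+)-albicanol | C=C1CC[C@H]2C(C)(C)CCC[C@]2(C)[C@H]1CO | intermediate
11 | albicanal | C=C1CC[C@H]2C(C)(C)CCC[C@]2(C)[C@H]1C=O | intermediate
12 | (R)-malic acid | O[C@@H](C(=O)O)CC(=O)O | starting material
13 | (R)-2-(trifluoroacetoxy)succinic anhydride | O=C1C[C@@H](OC(=O)C(F)(F)F)C(=O)O1 | intermediate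
14 | (R)-malic acid 1-methyl ester | O[C@@H](C(=O)OC)CC(=O)O | intermediate
15 | 4-tert-butyl 1-methyl (R)-malate | O[C@@H](C(=O)OC)CC(=O)OC(C)(C)C | intermediate
16 | 3-allyl 2-tert-butyl 1-methyl (1R,2S)-1-hydroxypropane-1,2,3-tricarboxylate | O[C@@H](C(=O)OC)[C@H](CC(=O)OCC=C)C(=O)OC(C)(C)C | intermediate
17 | O-trimethylsilyl ether of 16 | C[Si](C)(C)O[C@@H](C(=O)OC)[C@H](CC(=O)OCC=C)C(=O)OC(C)(C)C | intermediate
18 | 3-allyl 2-tert-butyl 1-methyl (1R,2S)-1-(albican-11-yloxy)propane-1,2,3-tricarboxylate | C=C1CC[C@H]2C(C)(C)CCC[C@]2(C)[C@H]1CO[C@@H](C(=O)OC)[C@H](CC(=O)OCC=C)C(=O)OC(C)(C)C | intermediate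
19 | 3-allyl 1-methyl 2-trimethylsilyl (1R,2S)-1-(albican-11-yloxy)propane-1,2,3-tricarboxylate | C=C1CC[C@H]2C(C)(C)CCC[C@]2(C)[C@H]1CO[C@@H](C(=O)OC)[C@H](CC(=O)OCC=C)C(=O)O[Si](C)(C)C | intermediate
20 | (1R,2S)-1-(albican-11-yloxy)propane-1,2,3-tricarboxylic acid 3-allyl 1-methyl diester | C=C1CC[C@H]2C(C)(C)CCC[C@]2(C)[C@H]1CO[C@@H](C(=O)OC)[C@H](CC(=O)OCC=C)C(=O)O | intermediate
21 | 4-allyl 1-methyl (R)-malate | O[C@@H](C(=O)OC)CC(=O)OCC=C | intermediate
22 | 2,3-diallyl 1-methyl (1R,2S)-1-hydroxypropane-1,2,3-tricarboxylate | O[C@@H](C(=O)OC)[C@H](CC(=O)OCC=C)C(=O)OCC=C | intermediate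
23 | O-trimethylsilyl ether of 22 | C[Si](C)(C)O[C@@H](C(=O)OC)[C@H](CC(=O)OCC=C)C(=O)OCC=C | intermediate
24 | (2E,6E)-farnesyl acetate | CC(=O)OC/C=C(C)/CC/C=C(C)/CCC=C(C)C | starting material
25 | (2E,6E,10E)-12-hydroxyfarnesyl acetate | CC(=O)OC/C=C(C)/CC/C=C(C)/CC/C=C(C)/CO | intermediate
26 | (2E,6E,10S,11S)-10,11-epoxy-12-hydroxyfarnesyl acetate | CC(=O)OC/C=C(C)/CC/C=C(C)/CC[C@@H]1O[C@@]1(C)CO | intermediate
27 | 12-O-TBS ether of 26 | CC(=O)OC/C=C(C)/CC/C=C(C)/CC[C@@H]1O[C@@]1(C)CO[Si](C)(C)C(C)(C)C | intermediate
28 | 3-O-trimethylsilyl ether of 29 | CC(C)(C)[Si](C)(C)OC[C@]1(C)[C@@H](O[Si](C)(C)C)CC[C@]2(C)[C@@H](COC(C)=O)C(=C)CC[C@@H]12 | intermediate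
29 | 3β-hydroxy-13-(tert-butyldimethylsilyloxy)albicanyl acetate | CC(C)(C)[Si](C)(C)OC[C@]1(C)[C@@H](O)CC[C@]2(C)[C@@H](COC(C)=O)C(=C)CC[C@@H]12 | intermediate
30 | 3-O-(imidazol-1-ylthiocarbonyl) derivative of 29 | CC(C)(C)[Si](C)(C)OC[C@]1(C)[C@@H](OC(=S)n3ccnc3)CC[C@]2(C)[C@@H](COC(C)=O)C(=C)CC[C@@H]12 | intermediate
31 | 13-(tert-butyldimethylsilyloxy)albicanyl acetate | CC(C)(C)[Si](C)(C)OC[C@]1(C)CCC[C@]2(C)[C@@H](COC(C)=O)C(=C)CC[C@@H]12 | intermediate
32 | 13-(tert-butyldimethylsilyloxy)albicanol | CC(C)(C)[Si](C)(C)OC[C@]1(C)CCC[C@]2(C)[C@@H](CO)C(=C)CC[C@@H]12 | intermediate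
33 | 13-(tert-butyldimethylsilyloxy)albicanal | CC(C)(C)[Si](C)(C)OC[C@]1(C)CCC[C@]2(C)[C@@H](C=O)C(=C)CC[C@@H]12 | intermediate
34 | 2,3-diallyl 1-methyl (1R,2S)-1-{[13-(TBS-oxy)albican-11-yl]oxy}propane-1,2,3-tricarboxylate | CC(C)(C)[Si](C)(C)OC[C@]1(C)CCC[C@]2(C)[C@@H](CO[C@@H](C(=O)OC)[C@H](CC(=O)OCC=C)C(=O)OCC=C)C(=C)CC[C@@H]12 | intermediate
35 | 2,3-diallyl 1-methyl (1R,2S)-1-[(13-hydroxyalbican-11-yl)oxy]propane-1,2,3-tricarboxylate | OC[C@]1(C)CCC[C@]2(C)[C@@H](CO[C@@H](C(=O)OC)[C@H](CC(=O)OCC=C)C(=O)OCC=C)C(=C)CC[C@@H]12 | intermediate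
36 | tris-allyl ester of the target | C=C1CC[C@H]2C(C)(C)CCC[C@]2(C)[C@H]1CO[C@@H](C(=O)OC)[C@H](CC(=O)OCC=C)C(=O)OC[C@]1(C)CCC[C@]2(C)[C@@H](CO[C@@H](C(=O)OC)[C@H](CC(=O)OCC=C)C(=O)OCC=C)C(=C)CC[C@@H]12 | intermediate
37 | CNP0420141.2 | C=C1CC[C@H]2C(C)(C)CCC[C@]2(C)[C@H]1CO[C@@H](C(=O)OC)[C@H](CC(=O)O)C(=O)OC[C@]1(C)CCC[C@]2(C)[C@@H](CO[C@@H](C(=O)OC)[C@H](CC(=O)O)C(=O)O)C(=C)CC[C@@H]12 | target

**Step count and risks**

Total step count: 29. Longest linear sequence: 12 steps (steps 18–29, from farnesyl acetate).

Steps most likely to fail: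

1. Step 4 (Proposed new method). What may go wrong: ionisation of the cyclobutane before the conjugate addition, too slow attack by the hindered silyl-bearing carbon on the quaternary-forming centre, or protodesilylation of the α-silyl allyl group once the proton source is in the flask. Fallback: the annulation is divided into separately known operations with allyltrimethylsilane itself as the three-carbon unit. It sets out from 3 and 4: a Hosomi–Sakurai conjugate allylation (TiCl4, CH2Cl2, −78 °C, aqueous work-up) should give the 4-allyl keto ester F1 with the allyl group anti to the CMe2 bridge. SnCl4 in CH2Cl2 at 0 °C should then open the cyclobutane and close ring A by a Prins-type cation–olefin cyclisation with chloride capture, giving the 2-chloro decalin keto ester F2. Bu3SnH/AIBN removes the chlorine, and the route is rejoined at 8.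

2. Step 13 (step 26 is of the same type). What may go wrong: enolisation of the β,γ-unsaturated aldehyde under the Lewis acid (epimerisation at C-9 or migration of the exocyclic alkene into conjugation), or slow acetal formation with the electron-poor, hindered silyl ether so that the aldehyde is merely reduced. Fallback: a Williamson-type O-alkylation replaces the carbonyl route. It sets out from 10 and 16: 10 with Tf2O and 2,6-di-tert-butyl-4-methylpyridine (CH2Cl2, −78 °C) gives albicanyl triflate F3, and the sodium alkoxide of 16 (NaH, 15-crown-5, THF, −40 °C) displaces the triflate by SN2, which returns to 18.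

3. Step 21. What may go wrong: poor facial selectivity at the planar C-4 radical (axial instead of equatorial CH2OTBS), or reductive opening and deoxygenation of the 2,3-epoxy alcohol derivative before cyclisation. Fallback: a cationic epoxy-polyene cyclisation, in which the epoxide opens with inversion at C-4 in concert with C-4–C-5 bond formation, so that the (E)-CH2OTBS group must end equatorial. It sets out from 27: MeAlCl2 (CH2Cl2, −78 °C, aqueous work-up) should give the 3β,8α-diol 11-acetate F4, the C-8 cation being captured through the neighbouring acetate. Thiocarbonyldiimidazole/DMAP gives the 3-O-thiocarbonylimidazolide F5 (the tertiary 8-OH does not react), and Bu3SnH/AIBN gives the 8α-ol F6. SOCl2/pyridine (CH2Cl2, −78 °C) dehydrates the equatorial tertiary alcohol to the exocyclic alkene, and the route is rejoined at 31.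

**Further compounds**

F1 | step 4 | methyl 4-allyl-4,6,6-trimethyl-2-oxobicyclo[3.1.1]heptane-3-carboxylate (allyl anti to the CMe2 bridge) | C1[C@@H]2[C@](C)(CC=C)C(C(=O)OC)C(=O)[C@H]1C2(C)C
F2 | step 4 | methyl (1R,4aS,8aS)-7-chloro-5,5,8a-trimethyl-2-oxodecahydronaphthalene-1-carboxylate (either C-7 epimer) | O=C1CC[C@H]2C(C)(C)CC(Cl)C[C@]2(C)[C@H]1C(=O)OC
F3 | step 13 | albicanyl trifluoromethanesulfonate | C=C1CC[C@H]2C(C)(C)CCC[C@]2(C)[C@H]1COS(=O)(=O)C(F)(F)F
F4 | step 21 | 3β,8α-dihydroxy-13-(tert-butyldimethylsilyloxy)driman-11-yl acetate | C[C@@]1(O)CC[C@H]2[C@](C)(CO[Si](C)(C)C(C)(C)C)[C@@H](O)CC[C@]2(C)[C@H]1COC(C)=O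
F5 | step 21 | 3-O-(imidazol-1-ylthiocarbonyl) derivative of F4 | C[C@@]1(O)CC[C@H]2[C@](C)(CO[Si](C)(C)C(C)(C)C)[C@@H](OC(=S)n3ccnc3)CC[C@]2(C)[C@H]1COC(C)=O
F6 | step 21 | 8α-hydroxy-13-(tert-butyldimethylsilyloxy)driman-11-yl acetate | C[C@@]1(O)CC[C@H]2[C@](C)(CO[Si](C)(C)C(C)(C)C)CCC[C@]2(C)[C@H]1COC(C)=O
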